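**Retrosynthetic overview**

1. 27 ⇐ 25 (tert-butyl ester cleavage) ⇐ 15 + 24: the two halves are joined at the single bond between the CH2 on the stereocentre and the alkenyl CH of the (E)-CH=C(CH3) unit, by a nickel-catalysed reductive decarboxylative coupling. Both carbons enter as electrophiles (acyloxyphthalimide, alkenyl bromide) and are united through a primary alkyl radical.
2. Enabling feature: this CH2 is an unfunctionalised sp3 carbon between an sp2 CH and the isopropenyl-bearing CH. It can therefore be carried as CH2–CO2H, i.e. as C3 and C2(=O) of an oxan-2-one (δ-lactone) ring whose C4 is the stereocentre and whose C5–C6–O1 becomes the CH2CH2 arm to the Z-enoate; the carboxyl carbon leaves as CO2 in the key step.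
3. East half 15 ⇐ Still–Gennari (Z)-olefination of phosphonate 8 with 3-(furan-3-yl)propanal 12 ⇐ iodide 6 ⇐ opening of lactone 3 ⇐ Rh/(S)-BINAP 1,4-addition of an isopropenyl group to 5,6-dihydro-2H-pyran-2-one 1, which sets the only stereocentre.
4. West half 24 ⇐ (E)-selective Wittig reaction of the α-homoprenyl ylide 19 with aldehyde 23 ⇐ zirconium-catalysed methylalumination/bromination of pent-4-yn-1-ol 20, which fixes the (E)-bromoalkene.
5. Rings: none is formed. The furan comes from furan-3-carbaldehyde 9, and the lactone ring of 1 is opened in step 2.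

Key step: step 14

Assumption: the sense of induction of (S)-BINAP in step 1 is taken from the established model for rhodium-catalysed 1,4-additions to this lactone; should it prove opposite, (R)-BINAP is used and nothing else changes.

**Route**

Step 1
Reactants: 1 5,6-dihydro-2H-pyran-2-one; 2 potassium trifluoro(prop-1-en-2-yl)borate
Product: 3 (4S)-4-(prop-1-en-2-yl)oxan-2-one
Conditions: [Rh(cod)2]BF4 (3 mol%), (S)-BINAP (3.3 mol%), toluene/H2O 10:1, 100 °C
Reagents that add atoms: none
Why: Hayashi–Miyaura rhodium-catalysed asymmetric 1,4-addition, in which the isopropenyl group passes from boron to monovalent rhodium, inserts into the lactone C=C inside the (S)-BINAP pocket and the rhodium enolate is protonated by water, so that the ligand sets the single stereocentre of the target (expected S).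

Step 2
Reactants: 3 (4S)-4-(prop-1-en-2-yl)oxan-2-one
Product: 5 prop-2-en-1-yl (3S)-5-hydroxy-3-(prop-1-en-2-yl)pentanoate, via lithium carboxylate 4 (not isolated)
Conditions: LiOH (1.05 equiv), THF/H2O, 0 °C → rt; evaporation; then allyl bromide, DMF, rt
Reagents that add atoms: lithium hydroxide, [Li+].[OH-]; allyl bromide (3-bromoprop-1-ene), C=CCBr
Why: Saponification opens the lactone by acyl–oxygen cleavage without touching the stereocentre, and SN2 O-alkylation of the carboxylate traps the open form as an allyl ester that can later be removed under neutral conditions.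

Step 3
Reactants: 5 prop-2-en-1-yl (3S)-5-hydroxy-3-(prop-1-en-2-yl)pentanoate
Product: 6 prop-2-en-1-yl (3R)-5-iodo-3-(prop-1-en-2-yl)pentanoate
Conditions: I2, PPh3, imidazole, CH2Cl2, 0 °C → rt
Reagents that add atoms: iodine, II
Why: Appel-type iodination (Garegg–Samuelsson conditions) converts the primary alcohol through its alkoxyphosphonium salt into the iodide under neutral conditions that prevent relactonisation; the descriptor changes only because iodine raises the CIP rank of that arm.

Step 4
Reactants: 6 prop-2-en-1-yl (3R)-5-iodo-3-(prop-1-en-2-yl)pentanoate; 7 methyl 2-[bis(2,2,2-trifluoroethoxy)phosphoryl]acetate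
Product: 8 1-methyl 7-(prop-2-en-1-yl) (5S)-2-[bis(2,2,2-trifluoroethoxy)phosphoryl]-5-(prop-1-en-2-yl)heptanedioate (both epimers at C2)
Conditions: NaH, DMF, 0 °C (7, 1.5 equiv); then 6, rt → 40 °C
Reagents that add atoms: none
Why: SN2 C-alkylation of the stabilised phosphonoacetate anion by an unhindered primary iodide; the new centre next to phosphorus forms unselectively and is irrelevant because it becomes sp2 in step 7.

Step 5
Reactants: 9 furan-3-carbaldehyde; 10 (triphenylphosphoranylidene)acetaldehyde
Product: 11 (2E)-3-(furan-3-yl)prop-2-enal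
Conditions: toluene, 80 °C
Reagents that add atoms: none
Why: Wittig reaction of a formyl-stabilised ylide with an aromatic aldehyde, which should give the (E)-enal by two-carbon homologation.

Step 6
Reactants: 11 (2E)-3-(furan-3-yl)prop-2-enal
Product: 12 3-(furan-3-yl)propanal
Conditions: Hantzsch ester (diethyl 2,6-dimethyl-1,4-dihydropyridine-3,5-dicarboxylate), dibenzylammonium trifluoroacetate (5 mol%), THF, rt
Reagents that add atoms: none
Why: Organocatalytic transfer hydrogenation, in which the iminium ion of the enal accepts hydride from the Hantzsch ester at the β-carbon, so only the conjugated C=C is reduced and the furan and the aldehyde remain.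

Step 7
Reactants: 8 1-methyl 7-(prop-2-en-1-yl) (5S)-2-[bis(2,2,2-trifluoroethoxy)phosphoryl]-5-(prop-1-en-2-yl)heptanedioate; 12 3-(furan-3-yl)propanal
Product: 13 1-methyl 7-(prop-2-en-1-yl) (2Z,5S)-2-[3-(furan-3-yl)propylidene]-5-(prop-1-en-2-yl)heptanedioate
Conditions: KN(SiMe3)2, 18-crown-6, THF, −78 °C; then 12, −78 °C
Reagents that add atoms: none
Why: Still–Gennari variant of the Horner–Wadsworth–Emmons olefination, where the electron-poor trifluoroethyl phosphonate and the crown-complexed potassium ion make elimination from the kinetic adduct fast and should give the (Z)-trisubstituted enoate with the ester cis to the furylethyl chain.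

Step 8
Reactants: 13 1-methyl 7-(prop-2-en-1-yl) (2Z,5S)-2-[3-(furan-3-yl)propylidene]-5-(prop-1-en-2-yl)heptanedioate
Product: 14 (3S,6Z)-9-(furan-3-yl)-6-(methoxycarbonyl)-3-(prop-1-en-2-yl)non-6-enoic acid
Conditions: Pd(PPh3)4 (3 mol%), morpholine, THF, rt; aqueous citric acid work-up
Reagents that add atoms: none
Why: Tsuji–Trost deallylation, in which zerovalent palladium ionises only the allyl ester to a π-allyl complex that morpholine captures, leaving the methyl ester, the furan and the alkenes untouched.

Step 9
Reactants: 14 (3S,6Z)-9-(furan-3-yl)-6-(methoxycarbonyl)-3-(prop-1-en-2-yl)non-6-enoic acid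
Product: 15 1,3-dioxo-1,3-dihydro-2H-isoindol-2-yl (3S,6Z)-9-(furan-3-yl)-6-(methoxycarbonyl)-3-(prop-1-en-2-yl)non-6-enoate
Conditions: N-hydroxyphthalimide, N,N'-diisopropylcarbodiimide, DMAP (cat.), CH2Cl2, rt
Reagents that add atoms: N-hydroxyphthalimide, O=C1c2ccccc2C(=O)N1O
Why: Steglich-type carbodiimide esterification gives the redox-active N-acyloxyphthalimide, a chromatography-stable radical precursor.

Step 10
Reactants: 16 tert-butyl (triphenylphosphoranylidene)acetate; 17 5-bromo-2-methylpent-2-ene
Product: 19 tert-butyl 6-methyl-2-(triphenylphosphoranylidene)hept-5-enoate, via phosphonium bromide 18 (not isolated)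
Conditions: K2CO3, NaI (cat.), MeCN, 80 °C
Reagents that add atoms: none
Why: Bestmann C-alkylation of an ester-stabilised ylide by the primary halide (iodide-catalysed SN2), after which carbonate deprotonates the phosphonium salt to regenerate a stabilised ylide carrying the homoprenyl group.

Step 11
Reactants: 20 pent-4-yn-1-ol
Product: 22 (4E)-5-bromo-4-methylpent-4-en-1-ol, via alkenylalane 21 (not isolated)
Conditions: AlMe3 (3 equiv), Cp2ZrCl2 (0.25 equiv), CH2Cl2, 0 °C → rt; then N-bromosuccinimide, THF, −30 °C; aqueous work-up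
Reagents that add atoms: trimethylaluminium, C[Al](C)C; N-bromosuccinimide, O=C1CCC(=O)N1Br
Why: Negishi zirconium-catalysed methylalumination adds methyl and aluminium syn across the terminal alkyne with aluminium on the terminal carbon, and bromodealumination with retention should give the (E)-bromoalkene.

Step 12
Reactants: 22 (4E)-5-bromo-4-methylpent-4-en-1-ol
Product: 23 (4E)-5-bromo-4-methylpent-4-enal
Conditions: Dess–Martin periodinane, CH2Cl2, 0 °C → rt
Reagents that add atoms: none
Why: Dess–Martin oxidation of the primary alcohol to the aldehyde without over-oxidation or effect on the bromoalkene.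

Step 13
Reactants: 23 (4E)-5-bromo-4-methylpent-4-enal; 19 tert-butyl 6-methyl-2-(triphenylphosphoranylidene)hept-5-enoate
Product: 24 tert-butyl (2E,6E)-7-bromo-6-methyl-2-(4-methylpent-3-en-1-yl)hepta-2,6-dienoate
Conditions: toluene, 90 °C
Reagents that add atoms: none
Why: Wittig reaction of an α-branched ester-stabilised ylide, whose reversible addition should lead to the (E)-trisubstituted enoate with the chain trans to the ester.

Step 14
Reactants: 15 1,3-dioxo-1,3-dihydro-2H-isoindol-2-yl (3S,6Z)-9-(furan-3-yl)-6-(methoxycarbonyl)-3-(prop-1-en-2-yl)non-6-enoate; 24 tert-butyl (2E,6E)-7-bromo-6-methyl-2-(4-methylpent-3-en-1-yl)hepta-2,6-dienoate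
Product: 25 1-tert-butyl 13-methyl (2E,6E,9S,12Z)-12-[3-(furan-3-yl)propylidene]-6-methyl-2-(4-methylpent-3-en-1-yl)-9-(prop-1-en-2-yl)trideca-2,6-dienedioate
Conditions: NiBr2·glyme (15 mol%), 4,4'-di-tert-butyl-2,2'-bipyridine (15 mol%), Zn dust (2.5 equiv), DMA, 25 °C
Reagents that add atoms: none
Why: Zinc reduces the precatalyst to zerovalent nickel, which inserts into the C–Br bond of 24 with retention to give an (E)-alkenyl complex of divalent nickel; single-electron reduction of 15 then releases phthalimide anion, CO2 and the primary radical at the CH2 next to the stereocentre, which the alkenylnickel species captures to give a trivalent nickel complex that reductively eliminates the new C(sp3)–C(sp2) bond, zinc closing the cycle. The closest known reaction type is the nickel-catalysed reductive decarboxylative cross-electrophile coupling of N-hydroxyphthalimide esters with aryl iodides and alkenyl bromides. No ring is closed and no stereocentre is created: the existing stereocentre is β to the radical carbon and belongs to no bond that is broken, and the (E)-geometry of the 2,2-disubstituted alkenyl partner is kept because such alkenyl–nickel bonds are configurationally stable. The step needs cross- over homo-coupling, which is secured by the two different activation modes (two-electron oxidative addition for the C(sp2)–Br bond, one-electron fragmentation for the redox-active ester). It also needs the radical to be trapped before it attacks the isopropenyl group (3-exo, reversible) or the trisubstituted enoate (5-exo or 6-endo, slowed by the β-alkyl group); both are slow radical clocks, so capture by nickel at this loading and at high concentration should stay ahead. Neither ester, the furan nor any C=C bond should be reduced by zinc under these conditions.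

Step 15
Reactants: 25 1-tert-butyl 13-methyl (2E,6E,9S,12Z)-12-[3-(furan-3-yl)propylidene]-6-methyl-2-(4-methylpent-3-en-1-yl)-9-(prop-1-en-2-yl)trideca-2,6-dienedioate
Product: 27 (2E,6E,9S,12Z)-12-[3-(furan-3-yl)propylidene]-13-methoxy-6-methyl-2-(4-methylpent-3-en-1-yl)-13-oxo-9-(prop-1-en-2-yl)trideca-2,6-dienoic acid (CNP0201108.2), via trimethylsilyl ester 26 (not isolated)
Conditions: Me3SiOTf, 2,6-lutidine, CH2Cl2, 0 °C → rt; then aqueous citric acid
Reagents that add atoms: trimethylsilyl trifluoromethanesulfonate, C[Si](C)(C)OS(=O)(=O)C(F)(F)F (its silyl group is found in 26 only)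
Why: Silyl triflate-mediated tert-butyl ester cleavage, in which O-silylation lets the tert-butyl group leave as isobutene under lutidine buffering and the silyl ester hydrolyses on work-up, while the methyl ester cannot ionise and the furan and alkenes see no protic acid.

**Compound list**

1 | 5,6-dihydro-2H-pyran-2-one | O=C1C=CCCO1 | starting material
2 | potassium trifluoro(prop-1-en-2-yl)borate | [K+].C=C(C)[B-](F)(F)F | starting material
3 | (4S)-4-(prop-1-en-2-yl)oxan-2-one | C=C(C)[C@@H]1CC(=O)OCC1 | intermediate
4 | lithium (3S)-5-hydroxy-3-(prop-1-en-2-yl)pentanoate | C=C(C)[C@H](CC(=O)[O-])CCO.[Li+] | intermediate (not isolated)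
5 | prop-2-en-1-yl (3S)-5-hydroxy-3-(prop-1-en-2-yl)pentanoate | C=C(C)[C@H](CC(=O)OCC=C)CCO | intermediate
6 | prop-2-en-1-yl (3R)-5-iodo-3-(prop-1-en-2-yl)pentanoate | C=C(C)[C@H](CC(=O)OCC=C)CCI | intermediate
7 | methyl 2-[bis(2,2,2-trifluoroethoxy)phosphoryl]acetate | COC(=O)CP(=O)(OCC(F)(F)F)OCC(F)(F)F | starting material
8 | 1-methyl 7-(prop-2-en-1-yl) (5S)-2-[bis(2,2,2-trifluoroethoxy)phosphoryl]-5-(prop-1-en-2-yl)heptanedioate (C2 epimers) | C=C(C)[C@H](CC(=O)OCC=C)CCC(C(=O)OC)P(=O)(OCC(F)(F)F)OCC(F)(F)F | intermediate
9 | furan-3-carbaldehyde | O=Cc1ccoc1 | starting material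
10 | (triphenylphosphoranylidene)acetaldehyde | O=CC=P(c1ccccc1)(c1ccccc1)c1ccccc1 | starting material
11 | (2E)-3-(furan-3-yl)prop-2-enal | O=C/C=C/c1ccoc1 | intermediate
12 | 3-(furan-3-yl)propanal | O=CCCc1ccoc1 | intermediate
13 | 1-methyl 7-(prop-2-en-1-yl) (2Z,5S)-2-[3-(furan-3-yl)propylidene]-5-(prop-1-en-2-yl)heptanedioate | C=C(C)[C@H](CC(=O)OCC=C)CC/C(=C/CCc1ccoc1)C(=O)OC | intermediate
14 | (3S,6Z)-9-(furan-3-yl)-6-(methoxycarbonyl)-3-(prop-1-en-2-yl)non-6-enoic acid | C=C(C)[C@H](CC(=O)O)CC/C(=C/CCc1ccoc1)C(=O)OC | intermediate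
15 | 1,3-dioxo-1,3-dihydro-2H-isoindol-2-yl (3S,6Z)-9-(furan-3-yl)-6-(methoxycarbonyl)-3-(prop-1-en-2-yl)non-6-enoate | C=C(C)[C@H](CC(=O)ON1C(=O)c2ccccc2C1=O)CC/C(=C/CCc1ccoc1)C(=O)OC | intermediate
16 | tert-butyl (triphenylphosphoranylidene)acetate | CC(C)(C)OC(=O)C=P(c1ccccc1)(c1ccccc1)c1ccccc1 | starting material
17 | 5-bromo-2-methylpent-2-ene | CC(C)=CCCBr | starting material
18 | [1-(tert-butoxy)-6-methyl-1-oxohept-5-en-2-yl]triphenylphosphonium bromide | CC(C)=CCCC(C(=O)OC(C)(C)C)[P+](c1ccccc1)(c1ccccc1)c1ccccc1.[Br-] | intermediate (not isolated)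
19 | tert-butyl 6-methyl-2-(triphenylphosphoranylidene)hept-5-enoate | CC(C)=CCCC(C(=O)OC(C)(C)C)=P(c1ccccc1)(c1ccccc1)c1ccccc1 | intermediate
20 | pent-4-yn-1-ol | C#CCCCO | starting material
21 | dimethyl{(1E)-5-[(dimethylalumanyl)oxy]-2-methylpent-1-en-1-yl}alumane | C[Al](C)/C=C(\C)CCCO[Al](C)C | intermediate (not isolated)
22 | (4E)-5-bromo-4-methylpent-4-en-1-ol | Br/C=C(\C)CCCO | intermediate
23 | (4E)-5-bromo-4-methylpent-4-enal | Br/C=C(\C)CCC=O | intermediate
24 | tert-butyl (2E,6E)-7-bromo-6-methyl-2-(4-methylpent-3-en-1-yl)hepta-2,6-dienoate | Br/C=C(\C)CC/C=C(\CCC=C(C)C)C(=O)OC(C)(C)C | intermediate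
25 | 1-tert-butyl 13-methyl (2E,6E,9S,12Z)-12-[3-(furan-3-yl)propylidene]-6-methyl-2-(4-methylpent-3-en-1-yl)-9-(prop-1-en-2-yl)trideca-2,6-dienedioate | C=C(C)[C@H](C/C=C(\C)CC/C=C(\CCC=C(C)C)C(=O)OC(C)(C)C)CC/C(=C/CCc1ccoc1)C(=O)OC | intermediate
26 | 13-methyl 1-(trimethylsilyl) (2E,6E,9S,12Z)-12-[3-(furan-3-yl)propylidene]-6-methyl-2-(4-methylpent-3-en-1-yl)-9-(prop-1-en-2-yl)trideca-2,6-dienedioate | C=C(C)[C@H](C/C=C(\C)CC/C=C(\CCC=C(C)C)C(=O)O[Si](C)(C)C)CC/C(=C/CCc1ccoc1)C(=O)OC | intermediate (not isolated)
27 | (2E,6E,9S,12Z)-12-[3-(furan-3-yl)propylidene]-13-methoxy-6-methyl-2-(4-methylpent-3-en-1-yl)-13-oxo-9-(prop-1-en-2-yl)trideca-2,6-dienoic acid (CNP0201108.2) | C=C(C)[C@H](C/C=C(\C)CC/C=C(\CCC=C(C)C)C(=O)O)CC/C(=C/CCc1ccoc1)C(=O)OC | target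

**Step count**

Total: 15 steps. Longest linear sequence: 9 steps (1, 2, 3, 4, 7, 8, 9, 14, 15).

**Steps most likely to fail**

Step 14. The primary radical may react within the molecule before nickel captures it (attack on the isopropenyl group followed by 1,2-alkenyl shift, or cyclisation onto the enoate), or it may be lost by hydrogen abstraction and homodimerisation. The fallback sets out from 15 and returns at 25, and replaces the radical–nickel union by a two-electron cross-coupling. 15 is irradiated with blue light together with bis(catecholato)diboron in DMA, where the radical is trapped by a stoichiometric boron reagent, to give the catechol boronate F1. This is transesterified in the same flask with pinacol and Et3N to the pinacol boronate F2. Suzuki–Miyaura coupling of F2 with 24 (Pd(OAc)2, SPhos, K3PO4, toluene/H2O, 80 °C) should then give 25.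

Step 1. Transfer of the α-branched alkenyl group from boron to rhodium may be slow against protodeboronation, and facial discrimination may be insufficient. The fallback sets out from 1 and returns at 5, and sets the stereocentre by desymmetrisation instead of conjugate addition. Copper-catalysed addition of isopropenylmagnesium bromide to 1 (CuBr·SMe2, Me3SiCl, THF, −78 °C) gives the racemic lactone F3. Saponification (NaOH, H2O) gives the sodium hydroxy-carboxylate F4, which is oxidised in the same flask (TEMPO, PhI(OAc)2, MeCN/H2O) to the achiral 3-(prop-1-en-2-yl)pentanedioic acid F5. Ac2O at reflux closes the cyclic anhydride F6. Alcoholysis with allyl alcohol under a cinchona-alkaloid catalyst (the pseudoenantiomer known to give this sense with 3-substituted glutaric anhydrides; toluene, −20 °C) should give the (S)-hemiester F7. Its free carboxyl group is converted into the isobutyl carbonic mixed anhydride F8 (isobutyl chloroformate, N-methylmorpholine, THF, −15 °C) and reduced with NaBH4 (THF/H2O, 0 °C) to 5.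

Step 10. SN2 alkylation of the weakly nucleophilic stabilised ylide by an unactivated primary halide may be sluggish, with loss of HBr from 17 competing. The fallback sets out from 17 and returns at 24, and replaces the Wittig reagent by a phosphonate. The sodium salt of tert-butyl diethylphosphonoacetate (NaH, DMF, 50 °C) is alkylated with 17 to give tert-butyl 2-(diethoxyphosphoryl)-6-methylhept-5-enoate F9. Horner–Wadsworth–Emmons reaction of F9 with 23 (LiCl, DBU, MeCN, rt) should give 24 after chromatographic removal of the (2Z)-isomer.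

**Further compounds**

F1 | step 14 | methyl (2Z)-2-[(3R)-3-(1,3,2-benzodioxaborol-2-ylmethyl)-4-methylpent-4-en-1-yl]-5-(furan-3-yl)pent-2-enoate | C=C(C)[C@H](CB1Oc2ccccc2O1)CC/C(=C/CCc1ccoc1)C(=O)OC
F2 | step 14 | methyl (2Z)-5-(furan-3-yl)-2-{(3R)-4-methyl-3-[(4,4,5,5-tetramethyl-1,3,2-dioxaborolan-2-yl)methyl]pent-4-en-1-yl}pent-2-enoate | C=C(C)[C@H](CB1OC(C)(C)C(C)(C)O1)CC/C(=C/CCc1ccoc1)C(=O)OC
F3 | step 1 | racemic 4-(prop-1-en-2-yl)oxan-2-one | C=C(C)C1CC(=O)OCC1
F4 | step 1 | sodium 5-hydroxy-3-(prop-1-en-2-yl)pentanoate (racemic) | C=C(C)C(CC(=O)[O-])CCO.[Na+]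
F5 | step 1 | 3-(prop-1-en-2-yl)pentanedioic acid | C=C(C)C(CC(=O)O)CC(=O)O
F6 | step 1 | 4-(prop-1-en-2-yl)oxane-2,6-dione | C=C(C)C1CC(=O)OC(=O)C1
F7 | step 1 | (3S)-5-oxo-5-(prop-2-en-1-yloxy)-3-(prop-1-en-2-yl)pentanoic acid | C=C(C)[C@H](CC(=O)OCC=C)CC(=O)O
F8 | step 1 | isobutyl carbonic mixed anhydride of F7 | C=C(C)[C@H](CC(=O)OCC=C)CC(=O)OC(=O)OCC(C)C
F9 | step 10 | tert-butyl 2-(diethoxyphosphoryl)-6-methylhept-5-enoate | CC(C)=CCCC(C(=O)OC(C)(C)C)P(=O)(OCC)OCC
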